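Alpha was fed 2.20 times the coupling partner of eta over the same dosing time, and at 30.0 min alpha kept 50.5% of its starting material against 66.1% in eta. Two new flasks hold equal charges and differ in how the partner goes in: ochre gets it all at the start, grey by feed.

| setting | eta | alpha | ochre | grey |
|---|---|---|---|---|
| starting material | 20 mM | 20 mM | 20 mM | 20 mM |
| coupling partner | 1 equiv (fed, over 30 min) | 2.2 equiv (fed, over 30 min) | 1.50 equiv | 1.50 equiv (fed, over 30 min) |
| free catalyst | 0.27 mol% | 0.27 mol% | 0.27 mol% | 0.27 mol% |
| remark | run made earlier | run made earlier | everything together at the start |  |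
| time |  |  | 30 min | 30 min |

| run | time / min | product / % | starting material / % |
|---|---|---|---|
| eta | 2.50 | 0.7 | 98.9 |
| eta | 8.00 | 4.2 | 96.6 |
| eta | 15.0 | 10.5 | 89.4 |
| eta | 20.0 | 18.7 | 82.1 |
| eta | 30.0 | 34.0 | 66.1 |
| alpha | 2.50 | 0.4 | 98.6 |
| alpha | 5.00 | 4.4 | 97.6 |
| alpha | 8.00 | 8.8 | 92.2 |
| alpha | 15.0 | 20.3 | 78.7 |
| alpha | 30.0 | 50.4 | 50.5 |

(readings scatter by 1 percentage point)



- which of the two ends with the higher amount of product, in percent of the starting material charged ("neither" if they lie within 2 percentage points) (ochre / grey / neither)
- product at the end, in percent of the starting material charged, ochre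
- product at the end, in percent of the starting material charged, grey

We reduce each run to its mean constant κ, the pseudo-first-order constant that takes the starting material from its charge to what is left in time t: κ = ln(charge/left)/t. Eta gives 0.0138 min⁻¹ and alpha 0.0228 min⁻¹. Beside κ we set m, the mean partner delivered up to t. The bench rule counts a fed flask as a batch holding its mean delivered partner, so m is 0.500 for eta and 1.10 for alpha, in eta half of the charge.

With κ proportional to m, the rule puts ochre at 71.1% product. But the rule stops working between these two runs: alpha over eta is 2.20 in m, and the same ratio in κ is 1.65, which is smaller. So we add a fixed time to the reciprocal, 1/κ = a + b/m, and the two runs give a = 20.1 min and b = 26.2 min.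

Using a mean in place of the curve needs a check. Alpha at 15.0 min has m = 0.550, and the line then gives 19.9% product, against a reading of 20.3% that scatters by 1 percentage point.

Grey has m = 0.750, so κ = 0.0182 min⁻¹ and its product is 42.0%. Ochre has m = 1.50, so κ = 0.0266 min⁻¹, its mean constant, and its product is 55.0%, more than grey.

The forecast names ochre, with ochre at 58% (50% to 66%) and grey at 42% (38% to 46%), which is above our ochre figure and level with our grey one: “Ochre ends higher, because partner is present from the start.”

The flasks give ochre 58.9% and grey 42.2%, so ochre ends ahead.

    starting material + free catalyst → catalyst intermediate A (k = 40.0 M⁻¹ s⁻¹)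
    coupling partner + catalyst intermediate A → catalyst intermediate B (k = 15.0 M⁻¹ s⁻¹)
    catalyst intermediate B → catalyst intermediate C (k = 0.550 s⁻¹)
    catalyst intermediate C → free catalyst + product (k = 5.00 s⁻¹)
    free catalyst ⇌ dormant form (K = 19.0, k = 8.40 × 10⁻⁴ s⁻¹)
    2 catalyst intermediate C → spent catalyst (k = 180 M⁻¹ s⁻¹)

Ochre's mean constant, read from its result, is 0.0296 min⁻¹ against our 0.0266 min⁻¹. The neighbouring flask is ochre at 5.0 mM of starting material, with equivalents and loading held, so m stands and the catalyst charged per litre is a quarter of ochre's. We take κ to follow the catalyst concentration, which gives 0.00741 min⁻¹ and 19.9% product. The neighbouring flask gives 22.3% product, with 78% of its starting material left.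

The numbers in the tables are simulated with made-up constants, and the scatter is random.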